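**Plan**

1. Target numbering: oxolane O1, C2 (aryl), C3 (OH, CH2OH), C4 (benzyl), C5. The retrosynthesis re-closes a γ-lactone from the CH2OH carbon on C3 (as C=O) to the benzylic CH2 on C4, exchanges the C3 hydroxyl for an acetyl group, and then cuts C2–C3. Further cuts are the O1–C2 ether bond (benzylation) and the bond from C4 to the benzylic carbon (aldol).
2. Enabling feature: C3 is quaternary and its hydroxymethyl carbon is cis to the C4 benzyl group, so both fit into one cis-fused five-membered lactone ring over C3–C4. In that ring C3 is the enolisable carbon of an α-acetyl lactone (acetyl = masked OH), held next to the O1–C2 benzyl ether.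
3. Forward order: the lactone (ring 1) is built by aldol addition and lactonisation, the benzyl ether chain is attached, C3 is acetylated, the oxolane (ring 2) closes by oxidative C2–C3 bond formation, then acetyl becomes acetate, the lactone is opened by hydrogenolysis, and the acid is reduced.
4. Stereochemistry: C4 comes from an Evans syn-aldol with (S)-4-benzyl oxazolidinone; C3 follows from C4 through the obligatory cis ring fusion; C2 from the convex-face preference of the aryl group; the C3–O bond forms with retention in the Baeyer–Villiger step; the benzylic lactone centre is erased at the end.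

Key step: step 8

Assumption: the α-acetyl lactone 12 is a keto–enol and epimer mixture at the acetyl-bearing carbon; it is drawn as the all-trans keto form, and this centre is reset in step 8. The target numbering O1, C2–C5 is used for these atoms in all intermediates.

**Step 1**
Reactants: 1 vanillin
Product: 2 4-formyl-2-methoxyphenyl pivalate
Conditions: PivCl, Et3N, DMAP (cat.), CH2Cl2, 0 °C → rt
Reagents that add atoms: pivaloyl chloride, CC(C)(C)C(=O)Cl
Why: O-acylation of the phenol (nucleophilic acyl substitution) gives a hindered aryl ester that deactivates this ring for the later oxidation and withstands the amide-base and borohydride steps.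

**Step 2**
Reactants: 3 (4S)-4-benzyl-1,3-oxazolidin-2-one; 4 methyl 4-chloro-4-oxobutanoate
Product: 5 methyl 4-[(4S)-4-benzyl-2-oxo-1,3-oxazolidin-3-yl]-4-oxobutanoate
Conditions: n-BuLi, THF, −78 °C; then 4, −78 → 0 °C
Reagents that add atoms: none
Why: N-acylation of the lithiated oxazolidinone by the acid chloride is the standard preparation of Evans imides, the methyl ester being inert at this temperature.

**Step 3**
Reactants: 5 methyl 4-[(4S)-4-benzyl-2-oxo-1,3-oxazolidin-3-yl]-4-oxobutanoate; 2 4-formyl-2-methoxyphenyl pivalate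
Product: 7 4-[(2S,3S)-3-{[(4S)-4-benzyl-2-oxo-1,3-oxazolidin-3-yl]carbonyl}-5-oxooxolan-2-yl]-2-methoxyphenyl pivalate (trans lactone imide), via syn-aldol adduct 6 (not isolated)
Conditions: Bu2BOTf, iPr2NEt, CH2Cl2, −78 → 0 °C; 2, −78 → 0 °C; pH 7 buffer, MeOH, H2O2, 0 °C; then pTsOH (cat.), CH2Cl2, rt
Reagents that add atoms: none
Why: Evans syn-aldol reaction, in which only the imide is enolised to the Z-boron enolate and the closed chair transition state under control of the (S)-benzyl auxiliary sets both new centres (3S,4S in 6), followed by acid-catalysed lactonisation of the γ-hydroxy ester to the trans-disubstituted lactone.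

**Step 4**
Reactants: 7 trans lactone imide
Product: 8 4-[(2S,3R)-3-(hydroxymethyl)-5-oxooxolan-2-yl]-2-methoxyphenyl pivalate
Conditions: NaBH4, THF/H2O (4:1), 0 °C → rt
Reagents that add atoms: none
Why: chemoselective reductive cleavage of the N-acyl oxazolidinone, whose activated imide carbonyl is reduced by NaBH4 much faster than the γ-lactone or the hindered aryl pivalate, without touching either stereocentre.

**Step 5**
Reactants: 9 [4-(benzyloxy)-3-methoxyphenyl]methanol
Product: 10 4-(benzyloxy)-3-methoxybenzyl 2,2,2-trichloroacetimidate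
Conditions: Cl3CCN, DBU (10 mol%), CH2Cl2, 0 °C; used crude
Reagents that add atoms: trichloroacetonitrile, ClC(Cl)(Cl)C#N
Why: base-catalysed addition of the benzylic alcohol to the nitrile (trichloroacetimidate formation) gives an acid-activatable benzyl donor.

**Step 6**
Reactants: 8 hydroxymethyl lactone; 10 trichloroacetimidate
Product: 11 4-[(2S,3R)-3-({[4-(benzyloxy)-3-methoxybenzyl]oxy}methyl)-5-oxooxolan-2-yl]-2-methoxyphenyl pivalate
Conditions: camphorsulfonic acid (5 mol%), CH2Cl2, 0 °C → rt
Reagents that add atoms: none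
Why: acid-catalysed O-benzylation with a trichloroacetimidate etherifies the primary alcohol under conditions that spare the lactone and the pivalate, which a base-mediated Williamson reaction would not.

**Step 7**
Reactants: 11 benzyl ether lactone
Product: 12 4-[(2S,3R,4R)-4-acetyl-3-({[4-(benzyloxy)-3-methoxybenzyl]oxy}methyl)-5-oxooxolan-2-yl]-2-methoxyphenyl pivalate
Conditions: LiN(SiMe3)2 (2.1 equiv), THF, −78 °C; AcCl (1.05 equiv), −78 → −40 °C; AcOH quench
Reagents that add atoms: acetyl chloride, CC(=O)Cl
Why: Claisen-type C-acylation of the lithium lactone enolate, the second equivalent of base taking up the more acidic β-keto lactone as it forms; the acetyl group enters trans to the neighbouring substituent, but this enolisable centre is reset in step 8.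

**Step 8**
Reactants: 12 α-acetyl lactone
Product: 14 (3S,3aR,6R,6aS)-6a-acetyl-6-[4-(benzyloxy)-3-methoxyphenyl]-3-[3-methoxy-4-(pivaloyloxy)phenyl]tetrahydro-1H,3H-furo[3,4-c]furan-1-one, via oxocarbenium ion 13 (not isolated)
Conditions: DDQ (20 mol%), LiClO4 (0.1 M), 2,6-di-tert-butyl-4-methylpyridine, 4 Å MS, MeCN/CH2Cl2, rt; divided cell, graphite-felt anode, Pt cathode (catholyte LiClO4, AcOH, MeCN), constant current, about 2.2 F per mole
Reagents that add atoms: none
Why: Proposed new method: DDQ, kept in its oxidised form at the anode, takes a hydride from the ether CH2 (C2) of the dialkoxybenzyl group and the aryl-stabilised oxocarbenium ion 13 is attacked through C3 by the enol of the α-acetyl lactone; the closest known reactions are DDQ-mediated dehydrogenative couplings of benzyl ethers with ketones and 1,3-dicarbonyl compounds and DDQ-mediated oxidative cyclisations of benzylic ethers onto tethered enol nucleophiles, with anodic regeneration of DDQ known from mediated oxidations. The oxolane ring closes in a 5-endo-trig mode with respect to the O1=C2 bond (enol-exo for the nucleophile), a mode that oxocarbenium ions accept in Prins-type oxolane syntheses. C3 is controlled by C4, because the CH2–O tether reaches only the enol face on its own side and the bicycle must be cis-fused. C2 is controlled by the bicycle, the aryl group taking the convex face cis to acetyl, and reversible C2–C3 heterolysis of the 1,3-dicarbonyl adduct would allow equilibration to this isomer. The step needs oxidation at the ether CH2 and not at the lactone benzylic CH or at C2–H of the product: the first is secured by the alkoxy-versus-acyloxy difference at carbon and by the pivalate-deactivated ring, the second by the acceptor-laden quaternary C3 next to C2. Molecular sieves protect 13 from hydrolysis, the hindered pyridine takes up the protons released on reoxidation of DDQH2, and the mediator holds the anode below the potential of direct arene oxidation.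

**Step 9**
Reactants: 14 bridgehead acetyl furofuranone
Product: 15 (3S,3aR,6R,6aR)-6-[4-(benzyloxy)-3-methoxyphenyl]-3-[3-methoxy-4-(pivaloyloxy)phenyl]-1-oxotetrahydro-1H,3H-furo[3,4-c]furan-6a-yl acetate
Conditions: mCPBA, Na2HPO4, CH2Cl2, 0 °C → reflux
Reagents that add atoms: 3-chloroperbenzoic acid, OOC(=O)c1cccc(Cl)c1
Why: Baeyer–Villiger oxidation, in which the quaternary carbon of the tetrahedral peracid adduct migrates in preference to methyl and with retention, so the acetyl group becomes an acetate on the same face of C3.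

**Step 10**
Reactants: 15 bridgehead acetate
Product: 16 (2R,3R,4S)-3-(acetyloxy)-2-(4-hydroxy-3-methoxyphenyl)-4-{[3-methoxy-4-(pivaloyloxy)phenyl]methyl}oxolane-3-carboxylic acid
Conditions: H2 (1 atm), 10% Pd/C, EtOAc, rt
Reagents that add atoms: none
Why: heterogeneous hydrogenolysis removes the O-benzyl group and cleaves the benzylic acyloxy C–O bond of the strained lactone, a better leaving group on a less hindered carbon than the C2–O1 ether next to the fully substituted, acceptor-bearing C3, so the lactone stereocentre becomes CH2 while C2, C3 and C4 stay untouched.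

**Step 11**
Reactants: 16 acetoxy acid
Product: 17 (2R,3S,4S)-2-(4-hydroxy-3-methoxyphenyl)-4-(4-hydroxy-3-methoxybenzyl)-3-(hydroxymethyl)oxolan-3-ol (target)
Conditions: LiAlH4 (excess), THF, 0 → 40 °C; aq. potassium sodium tartrate work-up
Reagents that add atoms: none
Why: hydride reduction by LiAlH4 converts the carboxylic acid into the CH2OH group and cleaves the acetate and pivalate esters in the same operation, without affecting the ring stereocentres.

**Compound list**

1 | vanillin | COc1cc(C=O)ccc1O | starting material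
2 | 4-formyl-2-methoxyphenyl pivalate | COc1cc(C=O)ccc1OC(=O)C(C)(C)C | intermediate
3 | (4S)-4-benzyl-1,3-oxazolidin-2-one | O=C1N[C@@H](Cc2ccccc2)CO1 | starting material
4 | methyl 4-chloro-4-oxobutanoate | COC(=O)CCC(Cl)=O | starting material
5 | methyl 4-[(4S)-4-benzyl-2-oxo-1,3-oxazolidin-3-yl]-4-oxobutanoate | COC(=O)CCC(=O)N1[C@@H](Cc2ccccc2)COC1=O | intermediate
6 | methyl (3S,4S)-3-{[(4S)-4-benzyl-2-oxo-1,3-oxazolidin-3-yl]carbonyl}-4-hydroxy-4-[3-methoxy-4-(pivaloyloxy)phenyl]butanoate (syn-aldol adduct, not isolated) | COC(=O)C[C@H](C(=O)N1[C@@H](Cc2ccccc2)COC1=O)[C@H](O)c1ccc(OC(=O)C(C)(C)C)c(OC)c1 | intermediate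
7 | 4-[(2S,3S)-3-{[(4S)-4-benzyl-2-oxo-1,3-oxazolidin-3-yl]carbonyl}-5-oxooxolan-2-yl]-2-methoxyphenyl pivalate | O=C1O[C@H](c2ccc(OC(=O)C(C)(C)C)c(OC)c2)[C@@H](C(=O)N2[C@@H](Cc3ccccc3)COC2=O)C1 | intermediate
8 | 4-[(2S,3R)-3-(hydroxymethyl)-5-oxooxolan-2-yl]-2-methoxyphenyl pivalate | O=C1O[C@H](c2ccc(OC(=O)C(C)(C)C)c(OC)c2)[C@@H](CO)C1 | intermediate
9 | [4-(benzyloxy)-3-methoxyphenyl]methanol | COc1cc(CO)ccc1OCc1ccccc1 | starting material
10 | 4-(benzyloxy)-3-methoxybenzyl 2,2,2-trichloroacetimidate | COc1cc(COC(=N)C(Cl)(Cl)Cl)ccc1OCc1ccccc1 | intermediate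
11 | 4-[(2S,3R)-3-({[4-(benzyloxy)-3-methoxybenzyl]oxy}methyl)-5-oxooxolan-2-yl]-2-methoxyphenyl pivalate | O=C1O[C@H](c2ccc(OC(=O)C(C)(C)C)c(OC)c2)[C@@H](COCc2ccc(OCc3ccccc3)c(OC)c2)C1 | intermediate
12 | 4-[(2S,3R,4R)-4-acetyl-3-({[4-(benzyloxy)-3-methoxybenzyl]oxy}methyl)-5-oxooxolan-2-yl]-2-methoxyphenyl pivalate | O=C1O[C@H](c2ccc(OC(=O)C(C)(C)C)c(OC)c2)[C@@H](COCc2ccc(OCc3ccccc3)c(OC)c2)[C@@H]1C(C)=O | intermediate
13 | (E)-oxocarbenium ion from hydride loss at the ether CH2 of 12 (cation, not isolated) | O=C1O[C@H](c2ccc(OC(=O)C(C)(C)C)c(OC)c2)[C@@H](C/[O+]=C/c2ccc(OCc3ccccc3)c(OC)c2)[C@@H]1C(C)=O | intermediate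
14 | (3S,3aR,6R,6aS)-6a-acetyl-6-[4-(benzyloxy)-3-methoxyphenyl]-3-[3-methoxy-4-(pivaloyloxy)phenyl]tetrahydro-1H,3H-furo[3,4-c]furan-1-one | O=C1O[C@H](c3ccc(OC(=O)C(C)(C)C)c(OC)c3)[C@H]2CO[C@H](c3ccc(OCc4ccccc4)c(OC)c3)[C@@]12C(C)=O | intermediate
15 | (3S,3aR,6R,6aR)-6-[4-(benzyloxy)-3-methoxyphenyl]-3-[3-methoxy-4-(pivaloyloxy)phenyl]-1-oxotetrahydro-1H,3H-furo[3,4-c]furan-6a-yl acetate | O=C1O[C@H](c3ccc(OC(=O)C(C)(C)C)c(OC)c3)[C@H]2CO[C@H](c3ccc(OCc4ccccc4)c(OC)c3)[C@@]12OC(C)=O | intermediate
16 | (2R,3R,4S)-3-(acetyloxy)-2-(4-hydroxy-3-methoxyphenyl)-4-{[3-methoxy-4-(pivaloyloxy)phenyl]methyl}oxolane-3-carboxylic acid | COc1cc(C[C@H]2CO[C@H](c3ccc(O)c(OC)c3)[C@@]2(OC(C)=O)C(=O)O)ccc1OC(=O)C(C)(C)C | intermediate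
17 | (2R,3S,4S)-2-(4-hydroxy-3-methoxyphenyl)-4-(4-hydroxy-3-methoxybenzyl)-3-(hydroxymethyl)oxolan-3-ol | COc1cc(C[C@H]2CO[C@H](c3ccc(O)c(OC)c3)[C@@]2(O)CO)ccc1O | target

**Step count**

Total: 11 steps. Longest linear sequence: 9 steps (steps 2, 3, 4, 6, 7, 8, 9, 10, 11).

**Steps most likely to fail**

Step 8 (anodic cyclisation). The oxocarbenium ion may be hydrolysed or over-oxidised before it is captured, the 5-endo closure onto a fully substituted carbon may be slow, or the aryl group may not settle cleanly on the convex face. The fallback makes the same C2–C3 bond and the same ring by carbenoid C–H insertion, which is established for benzyloxymethyl diazo lactones of this class. It sets out from 12. Deacylative diazo transfer (4-acetamidobenzenesulfonyl azide, DBU, MeCN, 0 °C) would give 4-[(2S,3R)-3-({[4-(benzyloxy)-3-methoxybenzyl]oxy}methyl)-4-diazo-5-oxooxolan-2-yl]-2-methoxyphenyl pivalate F1. Rh2(OAc)4 (1 mol%) in CH2Cl2 at reflux should insert the carbenoid into the benzylic ether C–H bond and give the cis-fused furofuranone with a bridgehead hydrogen, expected mainly as the 6-endo-aryl isomer F2. Catalytic BF3·OEt2 in CH2Cl2 at 0 °C would equilibrate the electron-rich benzylic ether centre to the 6-exo-aryl furofuranone F3. Deprotonation at the bridgehead with LiN(SiMe3)2 (THF, −78 °C) and C-acetylation with acetyl chloride, which can only give the cis-fused product, comes back to the route at 14.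

Step 9 (Baeyer–Villiger oxidation). Migration of the electron-poor quaternary carbon may be too slow, so that oxidation of the electron-rich arene, or no reaction, prevails. The fallback removes the acetyl group and brings in the oxygen as an electrophile. It sets out from 14. Retro-Claisen cleavage with anhydrous NaOMe (1 equiv, THF, −40 → 0 °C) releases the bridgehead lactone enolate and methyl acetate. The enolate is oxidised in the same flask with 2-(phenylsulfonyl)-3-phenyloxaziridine at −78 °C to the bridgehead tertiary alcohol (3S,3aR,6R,6aR)-6-[4-(benzyloxy)-3-methoxyphenyl]-6a-hydroxy-3-[3-methoxy-4-(pivaloyloxy)phenyl]tetrahydro-1H,3H-furo[3,4-c]furan-1-one F4; the cis ring fusion allows only this configuration. Ac2O, DMAP and Et3N in CH2Cl2 then give the acetate and come back to the route at 15.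

Step 10 (hydrogenolysis). Once the phenol on the C2 aryl group is unmasked, cleavage of the C2–O1 benzylic ether may compete with cleavage of the lactone C–O bond, or the lactone on the acyloxy-substituted ring may react sluggishly. The fallback inverts the order of the last two operations so that the bond to be cut is the electronically favoured one. It sets out from 15. LiAlH4 (THF, 0 °C → rt) reduces the lactone to the diol and removes acetate and pivalate, giving (2R,3S,4R)-2-[4-(benzyloxy)-3-methoxyphenyl]-4-[(S)-hydroxy(4-hydroxy-3-methoxyphenyl)methyl]-3-(hydroxymethyl)oxolan-3-ol F5, whose benzylic hydroxyl now sits para to a free phenol. Hydrogenolysis (H2, 10% Pd/C, EtOH, rt) removes the benzyl ether and this activated benzylic hydroxyl and comes back to the route at the target 17.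

**Further compounds**

F1 | step 8 | 4-[(2S,3R)-3-({[4-(benzyloxy)-3-methoxybenzyl]oxy}methyl)-4-diazo-5-oxooxolan-2-yl]-2-methoxyphenyl pivalate | O=C1O[C@H](c2ccc(OC(=O)C(C)(C)C)c(OC)c2)[C@@H](COCc2ccc(OCc3ccccc3)c(OC)c2)C1=[N+]=[N-]
F2 | step 8 | (3S,3aR,6R,6aS)-6-[4-(benzyloxy)-3-methoxyphenyl]-3-[3-methoxy-4-(pivaloyloxy)phenyl]tetrahydro-1H,3H-furo[3,4-c]furan-1-one (6-endo aryl) | O=C1O[C@H](c3ccc(OC(=O)C(C)(C)C)c(OC)c3)[C@H]2CO[C@@H](c3ccc(OCc4ccccc4)c(OC)c3)[C@@H]12
F3 | step 8 | (3S,3aR,6S,6aS)-6-[4-(benzyloxy)-3-methoxyphenyl]-3-[3-methoxy-4-(pivaloyloxy)phenyl]tetrahydro-1H,3H-furo[3,4-c]furan-1-one (6-exo aryl) | O=C1O[C@H](c3ccc(OC(=O)C(C)(C)C)c(OC)c3)[C@H]2CO[C@H](c3ccc(OCc4ccccc4)c(OC)c3)[C@@H]12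
F4 | step 9 | (3S,3aR,6R,6aR)-6-[4-(benzyloxy)-3-methoxyphenyl]-6a-hydroxy-3-[3-methoxy-4-(pivaloyloxy)phenyl]tetrahydro-1H,3H-furo[3,4-c]furan-1-one | O=C1O[C@H](c3ccc(OC(=O)C(C)(C)C)c(OC)c3)[C@H]2CO[C@H](c3ccc(OCc4ccccc4)c(OC)c3)[C@@]12O
F5 | step 10 | (2R,3S,4R)-2-[4-(benzyloxy)-3-methoxyphenyl]-4-[(S)-hydroxy(4-hydroxy-3-methoxyphenyl)methyl]-3-(hydroxymethyl)oxolan-3-ol | COc1cc([C@@H](O)[C@H]2CO[C@H](c3ccc(OCc4ccccc4)c(OC)c3)[C@@]2(O)CO)ccc1O
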